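The cyclohexane is disconnected at C1–C6 and C4–C5 (cyclohexanol numbering: C1 carbinol, C3 CHBr, C4 CCl). The unfunctionalised C5–C6 unit is a two-carbon dienophile; C1–C2–C3–C4 and the oxygen of the tertiary alcohol are the ring of a 3-bromo-2,5-disubstituted furan built on the carboxyl carbon of a camphanic-acid-derived cyclopentane. One Cu–bis(oxazoline)-catalysed [4+2] cycloaddition forms both bonds and a temporary O–C4 bridge that locks the 1,4-cis relationship between the oxygen on C1 and the future chlorine on C4. Exo diimide reduction then sets C3–Br, bromine-assisted chloride opening of the bridge gives C4–Cl with retention, and the dienophile's acyl group is excised by radical decarboxylation.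

Key step: step 7

Remark: numbered compounds are substrates, building blocks, intermediates and the target; auxiliary reagents are given by name and SMILES only. "Endo" means anti to the bridging oxygen.
Remark: (1S)-(−)-camphanic acid, but-1-yne, 3-acryloyl-1,3-oxazolidin-2-one and the (S,S)-t-Bu-box ligand are taken as commercial.

Step 1
Reactants: 1 (1S,4R)-4,7,7-trimethyl-3-oxo-2-oxabicyclo[2.2.1]heptane-1-carboxylic acid [(1S)-(−)-camphanic acid]
Product: 3 (1R)-1,2,2-trimethyl-3-oxocyclopentane-1-carboxylic acid, via disodium hydroxy-dicarboxylate 2 (not isolated)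
Conditions: NaOH (2.2 equiv), H2O, 80 °C; then pH 8 (NaHCO3), NaOCl (aq), 0 °C → rt; HCl to pH 2
Reagents that add atoms: sodium hydroxide, [Na+].[OH-]
Why: Saponification of the bicyclic lactone unmasks a tertiary α-hydroxy acid whose hypochlorite-mediated oxidative decarboxylation (O-chlorination, then loss of CO2 and chloride) should give the ketone, leaving the quaternary stereocentre bought with 1 untouched.

Step 2
Reactants: 3 (1R)-1,2,2-trimethyl-3-oxocyclopentane-1-carboxylic acid; 4 but-1-yne
Product: 6 1-[(1R)-1,2,2-trimethyl-3-oxocyclopentyl]pent-2-yn-1-one, via acid chloride 5 (not isolated)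
Conditions: (COCl)2, DMF (cat.), CH2Cl2, 0 °C → rt, concentrate; then but-1-yne, PdCl2(PPh3)2 (2 mol%), CuI (4 mol%), Et3N, THF, rt
Reagents that add atoms: but-1-yne (4), CCC#C
Why: Acid chloride formation followed by Pd/Cu-catalysed acyl Sonogashira coupling works for pivaloyl-type acid chlorides and passes through no free acylium ion, so the neopentyl quaternary centre cannot rearrange.

Step 3
Reactants: 6 1-[(1R)-1,2,2-trimethyl-3-oxocyclopentyl]pent-2-yn-1-one
Product: 8 (3R)-2,2,3-trimethyl-3-(5-methylfuran-2-yl)cyclopentan-1-one, via allenyl ketone 7 (not isolated)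
Conditions: CuI (10 mol%), Et3N–DMA (1:7), 100 °C
Reagents that add atoms: none
Why: Base-mediated propargyl–allenyl isomerisation and Cu(I)-catalysed cycloisomerisation of the allenyl ketone (carbonyl oxygen onto the allene terminus) should give the 2,5-disubstituted furan, the ethyl group of the ynone becoming the furan methyl.

Step 4
Reactants: 8 (3R)-2,2,3-trimethyl-3-(5-methylfuran-2-yl)cyclopentan-1-one
Product: 9 (1R,3R)-2,2,3-trimethyl-3-(5-methylfuran-2-yl)cyclopentan-1-ol (OH trans to the furyl group)
Conditions: (S)-Me-CBS (20 mol%), BH3·SMe2, THF, −20 °C; MeOH quench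
Reagents that add atoms: none
Why: Corey–Bakshi–Shibata reduction, in which the catalyst distinguishes the quaternary C2 flank (large) from the C5 methylene flank (small), should deliver hydride under reagent control to give the (1R)-alcohol whatever the weak bias of the remote quaternary centre.

Step 5
Reactants: 9 (1R,3R)-2,2,3-trimethyl-3-(5-methylfuran-2-yl)cyclopentan-1-ol
Product: 10 2-[(1R,3S)-3-bromo-1,2,2-trimethylcyclopentyl]-5-methylfuran (Br cis to the furyl group)
Conditions: PPh3, CBr4, 2,6-lutidine, toluene, 0 → 60 °C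
Reagents that add atoms: carbon tetrabromide, BrC(Br)(Br)Br
Why: Appel bromination displaces the activated oxygen by bromide in an SN2 step with inversion, which places bromine cis to the furyl group (3S), and the aromatic furan oxygen is too weak a nucleophile to intercept the activated alcohol.

Step 6
Reactants: 10 2-[(1R,3S)-3-bromo-1,2,2-trimethylcyclopentyl]-5-methylfuran
Product: 11 3-bromo-5-[(1R,3S)-3-bromo-1,2,2-trimethylcyclopentyl]-2-methylfuran
Conditions: NBS (1.05 equiv), DMF, −20 → 0 °C, dark
Reagents that add atoms: N-bromosuccinimide, O=C1CCC(=O)N1Br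
Why: Electrophilic aromatic bromination of the electron-rich 2,5-dialkylfuran under ionic conditions should occur at the β-position next to the methyl group, because the other β-position is shielded by the adjacent quaternary cyclopentyl carbon.

Step 7
Reactants: 11 3-bromo-5-[(1R,3S)-3-bromo-1,2,2-trimethylcyclopentyl]-2-methylfuran; 12 3-(prop-2-enoyl)-1,3-oxazolidin-2-one
Product: 13 3-{[(1R,2S,4S)-5-bromo-1-[(1R,3S)-3-bromo-1,2,2-trimethylcyclopentyl]-4-methyl-7-oxabicyclo[2.2.1]hept-5-en-2-yl]carbonyl}-1,3-oxazolidin-2-one (acyl group endo, on the carbon next to the cyclopentyl-bearing bridgehead)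
Conditions: [Cu((S,S)-t-Bu-box)](SbF6)2 (10 mol%), 3 Å MS, CH2Cl2, −78 → −40 °C; 12 in excess; used cold and crude
Reagents that add atoms: 3-(prop-2-enoyl)-1,3-oxazolidin-2-one (12), C=CC(=O)N1CCOC1=O
Why: The square-planar Cu(II)–bis(oxazoline) complex chelates 12 in the s-cis form and the furan adds to it in a concerted but asynchronous normal-demand [4+2] cycloaddition, the closest known reaction type being the Cu(II)–box-catalysed Diels–Alder reaction of furan with this same acrylimide. The carbocyclic six-membered ring is closed by suprafacial [4πs+2πs] addition across furan C2 and C5 (C4 and C1 of the future cyclohexane), and because the furan oxygen stays attached to both carbons the ring is born as a 7-oxabicyclo[2.2.1]heptene. The two bridgehead stereocentres are set together by the furan face that is attacked and are necessarily 1,4-cis through the oxygen bridge, while the acyl-bearing carbon is set by the endo orientation on the catalyst-exposed Cα-Re face (the (S,S)-ligand is expected to expose this face, as in the (2S)-endo cyclopentadiene adduct). Regiochemistry (CH2 terminus to the methyl-bearing carbon) should follow from the bromine-polarised, less hindered C2 terminus, and endo geometry from the fact that an exo acyl group would nearly eclipse the tert-alkyl bridgehead substituent. The step needs π-facial selectivity with respect to the cyclopentyl stereocentres, for which the substrate offers only a methyl-versus-ring-methylene difference at the quaternary carbon; it is therefore secured by the ligand, because with regiochemistry and endo geometry fixed the dienophile face chosen by the catalyst dictates which furan face reacts. The acyl group is temporary and also serves in step 10.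

Step 8
Reactants: 13 the endo cycloadduct of step 7
Product: 14 3-{[(1S,2S,4S,5S)-5-bromo-1-[(1R,3S)-3-bromo-1,2,2-trimethylcyclopentyl]-4-methyl-7-oxabicyclo[2.2.1]heptan-2-yl]carbonyl}-1,3-oxazolidin-2-one (both Br and acyl endo)
Conditions: KO2CN=NCO2K (excess, portionwise), AcOH, MeOH–CH2Cl2, 0 °C → rt
Reagents that add atoms: none
Why: Diimide reduction transfers two hydrogens in a concerted syn fashion to the strained bicyclic alkene from the exo (oxygen-bridge) face, the endo face being blocked by the acyl-bearing bridge, which leaves bromine endo (anti to the bridging oxygen), leaves C–Br bonds intact and ends the possibility of cycloreversion.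

Step 9
Reactants: 14 the saturated endo-bromo imide of step 8
Product: 16 (1S,2S,4S,5S)-5-bromo-1-[(1R,3S)-3-bromo-1,2,2-trimethylcyclopentyl]-4-methyl-7-oxabicyclo[2.2.1]heptane-2-carboxylic acid, via peroxy acid 15 (not isolated)
Conditions: LiOH, H2O2, THF–H2O, 0 °C; then Na2SO3; 1 M HCl
Reagents that add atoms: hydrogen peroxide, OO
Why: Hydroperoxide attacks the exocyclic imide carbonyl selectively (the standard cleavage of N-acyl oxazolidinones) and sulfite reduces the peracid, and these cold, weakly enolising conditions should avoid β-elimination of the oxygen bridge.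

Step 10
Reactants: 16 the oxygen-bridged endo-bromo acid of step 9
Product: 17 (1S,2S,4S,5S)-4-bromo-2-[(1R,3S)-3-bromo-1,2,2-trimethylcyclopentyl]-5-chloro-2-hydroxy-5-methylcyclohexane-1-carboxylic acid
Conditions: TiCl4 (2.5 equiv), CH2Cl2, −78 → −30 °C; aqueous buffer work-up
Reagents that add atoms: titanium tetrachloride, Cl[Ti](Cl)(Cl)Cl
Why: In this Lewis-acid ether cleavage with neighbouring-group participation, TiCl4 on the bridging oxygen should ionise the C–O bond at the methyl-bearing bridgehead, because that bond is anti-periplanar to the endo bromine (anchimeric assistance through a bromonium-like bridge) while the other bridgehead is inductively deactivated by the adjacent carboxylate, and chloride then enters the tertiary carbon anti to bromine, that is from the face the oxygen left, giving C–Cl with retention (cis to OH, trans to Br).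

Step 11
Reactants: 17 the chlorohydrin acid of step 10
Product: 19 (1R,3S,4S)-3-bromo-1-[(1R,3S)-3-bromo-1,2,2-trimethylcyclopentyl]-4-chloro-4-methylcyclohexan-1-ol, via thiohydroxamate ester 18 (not isolated)
Conditions: N-hydroxypyridine-2-thione, DCC, DMAP (cat.), CH2Cl2, 0 °C → rt, dark; then t-BuSH (excess), hν (tungsten lamp), rt
Reagents that add atoms: none
Why: Barton reductive decarboxylation fragments the thiohydroxamate ester to the secondary alkyl radical, which should abstract hydrogen from the thiol faster than it can engage the C–Br or C–Cl bonds, and no stereocentre is created or touched.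

Compound list
1 | (1S,4R)-4,7,7-trimethyl-3-oxo-2-oxabicyclo[2.2.1]heptane-1-carboxylic acid, (1S)-(−)-camphanic acid | CC1(C)[C@]2(C(O)=O)CC[C@@]1(C)C(=O)O2 | starting material
2 | disodium (1S,3R)-1-hydroxy-2,2,3-trimethylcyclopentane-1,3-dicarboxylate | CC1(C)[C@](O)(C([O-])=O)CC[C@@]1(C)C([O-])=O.[Na+].[Na+] | intermediate
3 | (1R)-1,2,2-trimethyl-3-oxocyclopentane-1-carboxylic acid | CC1(C)C(=O)CC[C@@]1(C)C(O)=O | intermediate
4 | but-1-yne | CCC#C | starting material
5 | (1R)-1,2,2-trimethyl-3-oxocyclopentane-1-carbonyl chloride | CC1(C)C(=O)CC[C@@]1(C)C(Cl)=O | intermediate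
6 | 1-[(1R)-1,2,2-trimethyl-3-oxocyclopentyl]pent-2-yn-1-one | CC1(C)C(=O)CC[C@@]1(C)C(=O)C#CCC | intermediate
7 | 1-[(1R)-1,2,2-trimethyl-3-oxocyclopentyl]penta-2,3-dien-1-one (allene axis not defined) | CC1(C)C(=O)CC[C@@]1(C)C(=O)C=C=CC | intermediate
8 | (3R)-2,2,3-trimethyl-3-(5-methylfuran-2-yl)cyclopentan-1-one | CC1(C)C(=O)CC[C@@]1(C)c1ccc(C)o1 | intermediate
9 | (1R,3R)-2,2,3-trimethyl-3-(5-methylfuran-2-yl)cyclopentan-1-ol | CC1(C)[C@H](O)CC[C@@]1(C)c1ccc(C)o1 | intermediate
10 | 2-[(1R,3S)-3-bromo-1,2,2-trimethylcyclopentyl]-5-methylfuran | CC1(C)[C@@H](Br)CC[C@@]1(C)c1ccc(C)o1 | intermediate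
11 | 3-bromo-5-[(1R,3S)-3-bromo-1,2,2-trimethylcyclopentyl]-2-methylfuran | CC1(C)[C@@H](Br)CC[C@@]1(C)c1cc(Br)c(C)o1 | intermediate
12 | 3-(prop-2-enoyl)-1,3-oxazolidin-2-one | C=CC(=O)N1CCOC1=O | starting material
13 | 3-{[(1R,2S,4S)-5-bromo-1-[(1R,3S)-3-bromo-1,2,2-trimethylcyclopentyl]-4-methyl-7-oxabicyclo[2.2.1]hept-5-en-2-yl]carbonyl}-1,3-oxazolidin-2-one | CC1(C)[C@@H](Br)CC[C@@]1(C)[C@]12[C@@H](C(=O)N3CCOC3=O)C[C@](C)(O1)C(Br)=C2 | intermediate
14 | 3-{[(1S,2S,4S,5S)-5-bromo-1-[(1R,3S)-3-bromo-1,2,2-trimethylcyclopentyl]-4-methyl-7-oxabicyclo[2.2.1]heptan-2-yl]carbonyl}-1,3-oxazolidin-2-one | CC1(C)[C@@H](Br)CC[C@@]1(C)[C@]12[C@@H](C(=O)N3CCOC3=O)C[C@](C)(O1)[C@@H](Br)C2 | intermediate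
15 | (1S,2S,4S,5S)-5-bromo-1-[(1R,3S)-3-bromo-1,2,2-trimethylcyclopentyl]-4-methyl-7-oxabicyclo[2.2.1]heptane-2-carboperoxoic acid | CC1(C)[C@@H](Br)CC[C@@]1(C)[C@]12[C@@H](C(=O)OO)C[C@](C)(O1)[C@@H](Br)C2 | intermediate
16 | (1S,2S,4S,5S)-5-bromo-1-[(1R,3S)-3-bromo-1,2,2-trimethylcyclopentyl]-4-methyl-7-oxabicyclo[2.2.1]heptane-2-carboxylic acid | CC1(C)[C@@H](Br)CC[C@@]1(C)[C@]12[C@@H](C(O)=O)C[C@](C)(O1)[C@@H](Br)C2 | intermediate
17 | (1S,2S,4S,5S)-4-bromo-2-[(1R,3S)-3-bromo-1,2,2-trimethylcyclopentyl]-5-chloro-2-hydroxy-5-methylcyclohexane-1-carboxylic acid | CC1(C)[C@@H](Br)CC[C@@]1(C)[C@@]1(O)[C@@H](C(O)=O)C[C@](C)(Cl)[C@@H](Br)C1 | intermediate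
18 | 2-sulfanylidenepyridin-1(2H)-yl ester of 17 (Barton ester) | CC1(C)[C@@H](Br)CC[C@@]1(C)[C@@]1(O)[C@@H](C(=O)On2ccccc2=S)C[C@](C)(Cl)[C@@H](Br)C1 | intermediate
19 | (1R,3S,4S)-3-bromo-1-[(1R,3S)-3-bromo-1,2,2-trimethylcyclopentyl]-4-chloro-4-methylcyclohexan-1-ol | CC1(C)[C@@H](Br)CC[C@@]1(C)[C@@]1(O)CC[C@](C)(Cl)[C@@H](Br)C1 | target

Total step count: 11
Longest linear sequence: 11 steps (1 → 19)

Steps most likely to fail

Step 7. The catalyst's facial preference may be transferred to the furan only in part: exo addition or reversed regiochemistry would each deliver the opposite furan face, the cis-bromocyclopentyl group may exert a mismatched bias, and the hindered adduct may revert on warming. Fallback, setting out from 11: facial control would be given up and the cycloaddition with 12 run without catalyst at 10–12 kbar in CH2Cl2 at room temperature. Compound 13 would be separated by chromatography at 0 °C from its principal contaminant, the opposite-face endo adduct 3-{[(1S,2R,4R)-5-bromo-1-[(1R,3S)-3-bromo-1,2,2-trimethylcyclopentyl]-4-methyl-7-oxabicyclo[2.2.1]hept-5-en-2-yl]carbonyl}-1,3-oxazolidin-2-one F1. F1 would be returned to 11 and 12 by cycloreversion in toluene at 60–80 °C and resubmitted. The route is rejoined at 13.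

Step 10. Ionisation may occur at the wrong bridgehead C–O bond, followed by a Wagner–Meerwein shift in the cyclopentylcarbinyl system, or chloride may attack the secondary carbon of the bromine bridge. Fallback, setting out from 14: the opening would be moved to the imide stage (TiCl4, 2.2 equiv, CH2Cl2, −78 °C). There the first equivalent is held as a chelate by the two imide carbonyls next to C1 and should deactivate the C1–O bond more strongly than a carboxylate does. This should give the ring-opened chlorohydrin imide F2. LiOH/H2O2 then Na2SO3 would cleave F2 through the peroxy acid F3 to 17, where the route is rejoined.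

Step 5. SN2 displacement at the neopentyl-type secondary carbon may be slow, with E2 elimination or a 1,2-methyl shift taking over. Fallback, setting out from 9: the in situ phosphonium activation would be replaced by a discrete sulfonate ester and a separate displacement. Tf2O and 2,6-lutidine in CH2Cl2 at −78 °C would give the triflate F4, and LiBr in DMF at 0 °C would displace it with inversion to give 10, where the route is rejoined.

Further compounds
F1 | step 7 | 3-{[(1S,2R,4R)-5-bromo-1-[(1R,3S)-3-bromo-1,2,2-trimethylcyclopentyl]-4-methyl-7-oxabicyclo[2.2.1]hept-5-en-2-yl]carbonyl}-1,3-oxazolidin-2-one | CC1(C)[C@@H](Br)CC[C@@]1(C)[C@@]12[C@H](C(=O)N3CCOC3=O)C[C@@](C)(O1)C(Br)=C2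
F2 | step 10 | 3-{[(1S,2S,4S,5S)-4-bromo-2-[(1R,3S)-3-bromo-1,2,2-trimethylcyclopentyl]-5-chloro-2-hydroxy-5-methylcyclohexyl]carbonyl}-1,3-oxazolidin-2-one | CC1(C)[C@@H](Br)CC[C@@]1(C)[C@@]1(O)[C@@H](C(=O)N2CCOC2=O)C[C@](C)(Cl)[C@@H](Br)C1
F3 | step 10 | (1S,2S,4S,5S)-4-bromo-2-[(1R,3S)-3-bromo-1,2,2-trimethylcyclopentyl]-5-chloro-2-hydroxy-5-methylcyclohexane-1-carboperoxoic acid | CC1(C)[C@@H](Br)CC[C@@]1(C)[C@@]1(O)[C@@H](C(=O)OO)C[C@](C)(Cl)[C@@H](Br)C1
F4 | step 5 | (1R,3R)-2,2,3-trimethyl-3-(5-methylfuran-2-yl)cyclopentyl trifluoromethanesulfonate | CC1(C)[C@H](OS(=O)(=O)C(F)(F)F)CC[C@@]1(C)c1ccc(C)o1
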